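The route rests on cutting the C3'–C4' bond of the side chain (C1' is bonded to ring C6 of the dihydropyranone; hydroxyls sit on C2', C4' and C6') and on treating the carbinol carbon C4', which lies between two CH2–CH(O) units, as a masked acyl dianion. In one flask a 2-silyl-1,3-dithiane is lithiated and alkylated by (S)-1,2-epoxyundecane, a 1,4-Brook rearrangement renews the carbanion, and this opens one oxirane of (R,R)-1,2:4,5-diepoxypentane, which forms C3'–C4' and delivers the anti-related oxygens on C2' and C6. The precursor is thus a dithiane bearing an epoxide, not a polyol; C4' is set last by hydroxyl-directed reduction.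

Key step: step 5

Remark on the chemistry: the target is read as (6S,2'S,4'S,6'S), so the C2', C4' and C6' hydroxyls are mutually syn and the ring oxygen on C6 is anti to the C2' hydroxyl. Locants: ring O1, C2 (carbonyl), C3=C4, C5, C6; side chain C1' (on C6) to C15'. TBS = tert-butyldimethylsilyl.

Step 1
Reactants: 1 (S)-2-(chloromethyl)oxirane ((S)-epichlorohydrin); 2 octylmagnesium bromide
Product: 4 (S)-2-nonyloxirane ((S)-1,2-epoxyundecane), via (S)-1-chloroundecan-2-ol 3 (not isolated)
Conditions: CuI (10 mol%), THF, −40 to −20 °C; then aq. NaOH (3 M), rt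
Reagents that add atoms: none
Why: Copper-catalysed Grignard opening of the oxirane at its CH2 terminus is followed by base-induced Williamson closure of chlorohydrin 3 onto the former CH2Cl carbon, and since the stereocentre of 1 is never touched, (S)-1 should give (S)-4.

Step 2
Reactants: 5 pentane-2,4-dione (acetylacetone); 6 chloroacetyl chloride
Product: 7 1,5-dichloropentane-2,4-dione
Conditions: 6 (3 equiv), AlCl3 (3 equiv), PhNO2, 60 °C; ice/aq. HCl
Reagents that add atoms: none
Why: AlCl3-mediated acyl exchange of a β-diketone (C-acylation by the acid chloride, then retro-Claisen loss of acetyl chloride, twice) is a reversible process that should be driven by escape of the volatile acetyl chloride, and no stereocentre is formed.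

Step 3
Reactants: 7 1,5-dichloropentane-2,4-dione
Product: 8 (2R,4R)-1,5-dichloropentane-2,4-diol
Conditions: H2 (80 atm), [RuCl2((S)-BINAP)]2·NEt3 (cat.), MeOH, 100 °C; recrystallisation
Reagents that add atoms: none
Why: Noyori asymmetric hydrogenation of a β-diketone, in which the (S)-BINAP–ruthenium catalyst reduces each chelated carbonyl from the same enantioface in turn, should give the C2-symmetric anti (2R,4R) diol, with the minor meso isomer removed by crystallisation.

Step 4
Reactants: 8 (2R,4R)-1,5-dichloropentane-2,4-diol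
Product: 9 (2R,4R)-1,2:4,5-diepoxypentane
Conditions: KOH (powdered), Et2O, rt
Reagents that add atoms: none
Why: Twofold intramolecular Williamson etherification, in which each alkoxide displaces the neighbouring primary chloride, leaves both carbinol stereocentres untouched.

Step 5
Reactants: 10 2-(tert-butyldimethylsilyl)-1,3-dithiane; 4 (S)-2-nonyloxirane; 9 (2R,4R)-1,2:4,5-diepoxypentane
Product: 15 2-[(2S)-2-(tert-butyldimethylsilyloxy)undecyl]-2-[(2R)-2-(tert-butyldimethylsilyloxy)-3-[(2R)-oxiran-2-yl]propyl]-1,3-dithiane, via 2-lithio-2-silyl-1,3-dithiane 11 (not isolated), via first lithium alkoxide 12 (not isolated), via Brook-rearranged 2-lithiodithiane 13 (not isolated), via epoxy lithium alkoxide 14 (not isolated)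
Conditions: t-BuLi, Et2O, −78 to −45 °C; 4, −78 to −25 °C; 9 (3 equiv), HMPA, Et2O, −78 to 0 °C; TBSCl, 0 °C to rt
Reagents that add atoms: tert-butyldimethylsilyl chloride (TBSCl), CC(C)(C)[Si](C)(C)Cl
Why: t-BuLi deprotonates C2 of 10 and anion 11 opens 4 at its CH2 terminus in Et2O, where alkoxide 12 persists; HMPA then triggers a 1,4-Brook rearrangement (silyl shift from carbon to oxygen) that regenerates a dithiane carbanion 13, which opens one oxirane of 9 at its CH2 terminus and so forms the C3'–C4' bond, and alkoxide 14 is capped by TBSCl. The closest known reaction type is the solvent-controlled three-component linchpin coupling of a 2-silyl-1,3-dithiane with two different epoxides (anion relay chemistry), which is also known with bis-electrophiles such as diepoxypentane and epichlorohydrin as the second partner. No ring is closed. No stereocentre is created: C6' comes from 4, C2' and ring C6 come from 9 (both openings occur at CH2, away from the C–O stereocentres), and the dithiane carbon C4' stays prochiral until step 9. The step needs ordered alkylation, secured by running the first alkylation in Et2O, where the silyl shift does not occur, and adding HMPA only together with the second electrophile. It also needs mono-opening of the bis-epoxide, secured by a threefold excess of 9, whose two oxiranes are homotopic so that either end gives the same product.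

Step 6
Reactants: 15 the bis-TBS epoxy dithiane; 16 ethyl propiolate
Product: 18 ethyl (5S,7R)-7-(tert-butyldimethylsilyloxy)-5-hydroxy-8-{2-[(2S)-2-(tert-butyldimethylsilyloxy)undecyl]-1,3-dithian-2-yl}oct-2-ynoate, via ethyl 3-lithiopropiolate 17 (not isolated)
Conditions: 16 (3 equiv), n-BuLi, THF, −78 °C; BF3·OEt2; then 15, −78 °C; aq. NH4Cl
Reagents that add atoms: none
Why: In this Yamaguchi–Hirao alkynylation the BF3-activated terminal oxirane is opened at CH2 by the lithium acetylide at −78 °C, where the ester, the dithiane and both silyl ethers are inert, and the C6 stereocentre is not involved.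

Step 7
Reactants: 18 the hydroxy ynoate dithiane
Product: 19 ethyl (5S,7R,11S)-7,11-bis(tert-butyldimethylsilyloxy)-5-hydroxy-9-oxoicos-2-ynoate
Conditions: PhI(OCOCF3)2 (1.5 equiv), MeCN/H2O (9:1), 0 °C; aq. NaHCO3 work-up
Reagents that add atoms: water, O
Why: Oxidative dethioketalisation by a hypervalent iodine reagent (S-activation, ring opening to a thionium ion, capture by water) should release the C4' ketone within minutes at 0 °C, conditions that spare TBS ethers, the alkynoate and the secondary alcohol (19 may equilibrate with its six-membered hemiketal, which is harmless because step 8 acylates the C6 oxygen).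

Step 8
Reactants: 19 the keto hydroxy ynoate
Product: 21 (6S)-6-[(2R,6S)-2,6-dihydroxy-4-oxopentadecyl]-5,6-dihydro-2H-pyran-2-one, via (Z)-enoate ester 20 (not isolated)
Conditions: H2 (1 atm), Pd/CaCO3 poisoned with Pb(OAc)2 (Lindlar catalyst), quinoline, EtOAc, rt; filter; 48% aq. HF, MeCN, 0 °C to rt
Reagents that add atoms: none
Why: Lindlar cis-semihydrogenation gives the (Z)-enoate, whose geometry holds the ester next to the C6 hydroxyl, so that aqueous HF should bring about lactonisation to the six-membered ring and cleave both TBS ethers in the same operation without touching a stereocentre.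

Step 9
Reactants: 21 the dihydroxy keto lactone
Product: 23 (6S)-6-[(2S,4S,6S)-2,4,6-trihydroxypentadecyl]-5,6-dihydro-2H-pyran-2-one, via diethylboryl chelate 22 (not isolated)
Conditions: Et2BOMe, THF/MeOH (4:1), −78 °C; NaBH4, −78 °C; AcOH; MeOH co-evaporation
Reagents that add atoms: none
Why: In this Narasaka–Prasad reduction Et2BOMe forms a six-membered boron chelate between the C4' ketone and a flanking β-hydroxyl and external hydride adds axially to give the syn-1,3-diol; because the C2' and C6' hydroxyls are themselves syn-related, chelation through either one should lead to the same (4'S) carbinol, while at −78 °C and with a non-basic work-up the conjugated lactone should stay intact.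

Compound list
1 | (S)-2-(chloromethyl)oxirane ((S)-epichlorohydrin) | ClC[C@@H]1CO1 | starting material
2 | octylmagnesium bromide | CCCCCCCC[Mg]Br | starting material
3 | (S)-1-chloroundecan-2-ol | CCCCCCCCC[C@H](O)CCl | intermediate
4 | (S)-2-nonyloxirane ((S)-1,2-epoxyundecane) | CCCCCCCCC[C@H]1CO1 | intermediate
5 | pentane-2,4-dione (acetylacetone) | CC(=O)CC(C)=O | starting material
6 | chloroacetyl chloride | ClCC(Cl)=O | starting material
7 | 1,5-dichloropentane-2,4-dione | ClCC(=O)CC(=O)CCl | intermediate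
8 | (2R,4R)-1,5-dichloropentane-2,4-diol | ClC[C@H](O)C[C@@H](O)CCl | intermediate
9 | (2R,4R)-1,2:4,5-diepoxypentane | C1[C@H](O1)C[C@@H]2CO2 | intermediate
10 | 2-(tert-butyldimethylsilyl)-1,3-dithiane | CC(C)(C)[Si](C)(C)C1SCCCS1 | starting material
11 | 2-lithio-2-(tert-butyldimethylsilyl)-1,3-dithiane | [Li]C1([Si](C)(C)C(C)(C)C)SCCCS1 | intermediate
12 | lithium (2S)-1-[2-(tert-butyldimethylsilyl)-1,3-dithian-2-yl]undecan-2-olate | CCCCCCCCC[C@H](O[Li])CC1([Si](C)(C)C(C)(C)C)SCCCS1 | intermediate
13 | 2-lithio-2-[(2S)-2-(tert-butyldimethylsilyloxy)undecyl]-1,3-dithiane | CCCCCCCCC[C@H](O[Si](C)(C)C(C)(C)C)CC1([Li])SCCCS1 | intermediate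
14 | lithium (2R)-1-{2-[(2S)-2-(tert-butyldimethylsilyloxy)undecyl]-1,3-dithian-2-yl}-3-[(2R)-oxiran-2-yl]propan-2-olate | CCCCCCCCC[C@H](O[Si](C)(C)C(C)(C)C)CC1(SCCCS1)C[C@H](O[Li])C[C@@H]2CO2 | intermediate
15 | 2-[(2S)-2-(tert-butyldimethylsilyloxy)undecyl]-2-[(2R)-2-(tert-butyldimethylsilyloxy)-3-[(2R)-oxiran-2-yl]propyl]-1,3-dithiane | CCCCCCCCC[C@H](O[Si](C)(C)C(C)(C)C)CC1(SCCCS1)C[C@H](O[Si](C)(C)C(C)(C)C)C[C@@H]2CO2 | intermediate
16 | ethyl propiolate (ethyl prop-2-ynoate) | C#CC(=O)OCC | starting material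
17 | ethyl 3-lithioprop-2-ynoate | [Li]C#CC(=O)OCC | intermediate
18 | ethyl (5S,7R)-7-(tert-butyldimethylsilyloxy)-5-hydroxy-8-{2-[(2S)-2-(tert-butyldimethylsilyloxy)undecyl]-1,3-dithian-2-yl}oct-2-ynoate | CCCCCCCCC[C@H](O[Si](C)(C)C(C)(C)C)CC1(SCCCS1)C[C@H](O[Si](C)(C)C(C)(C)C)C[C@@H](O)CC#CC(=O)OCC | intermediate
19 | ethyl (5S,7R,11S)-7,11-bis(tert-butyldimethylsilyloxy)-5-hydroxy-9-oxoicos-2-ynoate | CCCCCCCCC[C@H](O[Si](C)(C)C(C)(C)C)CC(=O)C[C@H](O[Si](C)(C)C(C)(C)C)C[C@@H](O)CC#CC(=O)OCC | intermediate
20 | ethyl (2Z,5S,7R,11S)-7,11-bis(tert-butyldimethylsilyloxy)-5-hydroxy-9-oxoicos-2-enoate | CCCCCCCCC[C@H](O[Si](C)(C)C(C)(C)C)CC(=O)C[C@H](O[Si](C)(C)C(C)(C)C)C[C@@H](O)C/C=C\C(=O)OCC | intermediate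
21 | (6S)-6-[(2R,6S)-2,6-dihydroxy-4-oxopentadecyl]-5,6-dihydro-2H-pyran-2-one | CCCCCCCCC[C@H](O)CC(=O)C[C@H](O)C[C@@H]1CC=CC(=O)O1 | intermediate
22 | (6S)-6-[(2R,6S)-2-(diethylboryloxy)-6-hydroxy-4-oxopentadecyl]-5,6-dihydro-2H-pyran-2-one (boron chelated to the ketone) | CCCCCCCCC[C@H](O)CC(=O)C[C@H](OB(CC)CC)C[C@@H]1CC=CC(=O)O1 | intermediate
23 | (6S)-6-[(2S,4S,6S)-2,4,6-trihydroxypentadecyl]-5,6-dihydro-2H-pyran-2-one | CCCCCCCCC[C@H](O)C[C@H](O)C[C@H](O)C[C@@H]1CC=CC(=O)O1 | target

Total step count: 9
Longest linear sequence: 8 steps (steps 2 to 9, from 5 to 23)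

Steps most likely to fail

Step 5. The process at risk is the timing and counting of the alkylations. If the silyl shift starts before 4 is consumed, anion 13 is alkylated by a second molecule of 4. If mono-opening of 9 is not clean, a second anion 13 opens the remaining oxirane. The fallback separates the two alkylations and sets out from 4. 2-Lithio-1,3-dithiane (1,3-dithiane, n-BuLi, THF, −20 °C) should open the oxirane to give (2S)-1-(1,3-dithian-2-yl)undecan-2-ol F1. Silylation (TBSCl, imidazole, DMF) gives tert-butyl{[(2S)-1-(1,3-dithian-2-yl)undecan-2-yl]oxy}dimethylsilane F2. Direct deprotonation of F2 (t-BuLi, THF/HMPA, −78 °C) generates 13 without any silyl shift. Anion 13 is added slowly to excess 9 to give 14, which is capped with TBSCl, and the fallback comes back to the route at 15.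

Step 6. The process at risk is the fate of the BF3-activated oxirane. It may rearrange (Meinwald shift) or be opened by the neighbouring silyl ether oxygen faster than by the weakly nucleophilic acetylide. The fallback builds the lactone by ring-closing metathesis and sets out from 15. Vinylmagnesium bromide with CuI (cat.) in THF at −30 °C should give (4S,6R)-6-(tert-butyldimethylsilyloxy)-7-{2-[(2S)-2-(tert-butyldimethylsilyloxy)undecyl]-1,3-dithian-2-yl}hept-1-en-4-ol F3. Acryloyl chloride and i-Pr2NEt in CH2Cl2 at 0 °C give the acrylate (4S,6R)-6-(tert-butyldimethylsilyloxy)-7-{2-[(2S)-2-(tert-butyldimethylsilyloxy)undecyl]-1,3-dithian-2-yl}hept-1-en-4-yl prop-2-enoate F4. PhI(OCOCF3)2 in MeCN/H2O at 0 °C unmasks the ketone (4S,6R,10S)-6,10-bis(tert-butyldimethylsilyloxy)-8-oxononadec-1-en-4-yl prop-2-enoate F5, which removes the sulfur before the metathesis. The second-generation Grubbs catalyst RuCl2(=CHPh)(H2IMes)(PCy3) in CH2Cl2 at 40 °C closes the ring to (6S)-6-[(2R,6S)-2,6-bis(tert-butyldimethylsilyloxy)-4-oxopentadecyl]-5,6-dihydro-2H-pyran-2-one F6. Treatment with 48% aq. HF in MeCN removes both silyl ethers, and the fallback comes back to the route at 21.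

Step 9. The process at risk is chemoselectivity and facial control. Hydride may add to the conjugated lactone, and two hydroxyls competing for boron may erode facial selectivity. The fallback reduces the ketone before the lactone exists and sets out from 19. 48% aq. HF in MeCN should give ethyl (5S,7R,11S)-5,7,11-trihydroxy-9-oxoicos-2-ynoate F7. Et2BOMe and NaBH4 in THF/MeOH at −78 °C give ethyl (5S,7R,9S,11S)-5,7,9,11-tetrahydroxyicos-2-ynoate F8. H2 over Pd/CaCO3 poisoned with Pb(OAc)2, with quinoline in EtOAc, gives ethyl (2Z,5S,7R,9S,11S)-5,7,9,11-tetrahydroxyicos-2-enoate F9. F9 is lactonised with PPTS in benzene, and the fallback comes back to the route at 23.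

Further compounds
F1 | step 5 | (2S)-1-(1,3-dithian-2-yl)undecan-2-ol | CCCCCCCCC[C@H](O)CC1SCCCS1
F2 | step 5 | tert-butyl{[(2S)-1-(1,3-dithian-2-yl)undecan-2-yl]oxy}dimethylsilane | CCCCCCCCC[C@H](O[Si](C)(C)C(C)(C)C)CC1SCCCS1
F3 | step 6 | (4S,6R)-6-(tert-butyldimethylsilyloxy)-7-{2-[(2S)-2-(tert-butyldimethylsilyloxy)undecyl]-1,3-dithian-2-yl}hept-1-en-4-ol | CCCCCCCCC[C@H](O[Si](C)(C)C(C)(C)C)CC1(SCCCS1)C[C@H](O[Si](C)(C)C(C)(C)C)C[C@@H](O)CC=C
F4 | step 6 | (4S,6R)-6-(tert-butyldimethylsilyloxy)-7-{2-[(2S)-2-(tert-butyldimethylsilyloxy)undecyl]-1,3-dithian-2-yl}hept-1-en-4-yl prop-2-enoate | CCCCCCCCC[C@H](O[Si](C)(C)C(C)(C)C)CC1(SCCCS1)C[C@H](O[Si](C)(C)C(C)(C)C)C[C@@H](OC(=O)C=C)CC=C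
F5 | step 6 | (4S,6R,10S)-6,10-bis(tert-butyldimethylsilyloxy)-8-oxononadec-1-en-4-yl prop-2-enoate | CCCCCCCCC[C@H](O[Si](C)(C)C(C)(C)C)CC(=O)C[C@H](O[Si](C)(C)C(C)(C)C)C[C@@H](OC(=O)C=C)CC=C
F6 | step 6 | (6S)-6-[(2R,6S)-2,6-bis(tert-butyldimethylsilyloxy)-4-oxopentadecyl]-5,6-dihydro-2H-pyran-2-one | CCCCCCCCC[C@H](O[Si](C)(C)C(C)(C)C)CC(=O)C[C@H](O[Si](C)(C)C(C)(C)C)C[C@@H]1CC=CC(=O)O1
F7 | step 9 | ethyl (5S,7R,11S)-5,7,11-trihydroxy-9-oxoicos-2-ynoate | CCCCCCCCC[C@H](O)CC(=O)C[C@H](O)C[C@@H](O)CC#CC(=O)OCC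
F8 | step 9 | ethyl (5S,7R,9S,11S)-5,7,9,11-tetrahydroxyicos-2-ynoate | CCCCCCCCC[C@H](O)C[C@H](O)C[C@H](O)C[C@@H](O)CC#CC(=O)OCC
F9 | step 9 | ethyl (2Z,5S,7R,9S,11S)-5,7,9,11-tetrahydroxyicos-2-enoate | CCCCCCCCC[C@H](O)C[C@H](O)C[C@H](O)C[C@@H](O)C/C=C\C(=O)OCC
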